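**Retrosynthetic overview**

1. The last three operations act on the side chain only: hydrolysis of a C4'/C5' isopropylidene ketal, reagent-controlled reduction of a C1' ketone, and esterification of the C3' hydroxyl with 13-methyltetradecanoic acid.
2. The C2'–C3' bond is cut by a boron aldol between a 4-acetyl bis-oxazole (C1', C2') and (4R,5S)-2,2,5-trimethyl-1,3-dioxolane-4-carbaldehyde (C3'–C6', from L-threitol acetonide), whose C4' centre directs C3'.
3. The acetyl group goes back, through the Weinreb amide, to a methyl ester at C4 of ring A.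
4. The strategy rests on this feature: ring A (oxazole substituted at C2 and C4, with C4 carrying C1'–C6') and ring B (oxazole substituted only at C5) are joined by one CH2 from C2 of ring A to C5 of ring B. Both rings and the bridge therefore map atom for atom onto a linear formamide–ketone–amide–serine chain, and both are closed in one operation (O1–C5 of ring A and O1–C5 of ring B) from methyl N-(4-formamido-3-oxobutanoyl)-L-serinate.
5. That chain comes from N-formylglycine, Meldrum's acid and L-serine methyl ester. Rings A and B form together in step 3, and no other ring is built.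

Key step: step 3

Assumption: C1'–C6' number the side chain from the carbinol carbon on C4 of ring A to the terminal methyl, and 2,3-O-isopropylidene-L-threitol is taken as the purchasable tartrate-derived building block.

**Route**

Step 1
Reactants: 1 N-formylglycine; 2 Meldrum's acid (2,2-dimethyl-1,3-dioxane-4,6-dione)
Product: 3 N-[2-(2,2-dimethyl-4,6-dioxo-1,3-dioxan-5-ylidene)-2-hydroxyethyl]formamide (enol form of the C-acylated Meldrum's acid)
Conditions: DCC, 4-(dimethylamino)pyridine (DMAP, 1.5 equiv), CH2Cl2, 0 °C → rt; filter; cold aq. KHSO4 wash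
Reagents that add atoms: none
Why: Carbodiimide activation of the acid and C-acylation of the Meldrum's acid anion is the standard entry to acyl Meldrum's acids from N-acylated amino acids, and glycine has no stereocentre to lose.

Step 2
Reactants: 3 acyl Meldrum's acid; 4 L-serine methyl ester hydrochloride
Product: 5 methyl N-(4-formamido-3-oxobutanoyl)-L-serinate
Conditions: Et3N (1.1 equiv), MeCN, 70 °C
Reagents that add atoms: none
Why: Thermolysis of the acyl Meldrum's acid expels acetone and CO2 to give an acylketene, which the free amine should trap much faster than the serine hydroxyl or the internal formamide N–H (acylketene aminolysis to a β-keto amide), leaving the serine centre untouched.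

Step 3
Reactants: 5 methyl N-(4-formamido-3-oxobutanoyl)-L-serinate
Product: 7 methyl 2-(1,3-oxazol-5-ylmethyl)-1,3-oxazole-4-carboxylate, via amido aldehyde 6 (not isolated)
Conditions: Dess–Martin periodinane (DMP, 1.1 equiv), CH2Cl2–MeCN, 0 °C; filter (Celite) into PPh3, I2 (4.5 equiv each), Et3N (9 equiv), CH2Cl2, 0 °C → rt
Reagents that add atoms: none
Why: Dess–Martin oxidation converts the primary serine alcohol into amido aldehyde 6, and the phosphonium iodide formed from PPh3 and I2 then drives two Robinson–Gabriel cyclodehydrations in the presence of Et3N; the closest known reactions are the single closures of an α-acylamino aldehyde and of an α-acylamino ketone under these same conditions. Ring A closes by 5-exo-trig attack of the central amide oxygen on the aldehyde carbon (O1–C5), after which the 5-hydroxyoxazoline is converted into its oxyphosphonium salt and loses Ph3PO together with the acidic C4 proton (α to the ester) to aromatise. Ring B closes in the same way by 5-exo-trig attack of the formamide oxygen on the ketone carbon (O1–C5) and phosphonium-assisted dehydration, and if the formamide is first dehydrated to the isocyanide, 5-endo-dig addition of the enol oxygen to the isocyanide carbon leads to the same 5-substituted oxazole. No stereocentre is created, and the serine centre is deliberately lost on aromatisation. The step needs site selectivity and O- over C-cyclisation: each amide oxygen has only one carbonyl placed for a five-membered ring (the crossed pairings would give four-membered rings), and the Z geometry of the secondary amide puts its oxygen next to the aldehyde while holding the acidic chain methylene away from it, which disfavours Knoevenagel closure to a pyrrolinone. One equivalent of periodinane at 0 °C and immediate transfer of 6 into the preformed phosphonium reagent are meant to keep oxidation of the chain methylene and self-condensation of the aldehyde behind the two ring closures.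

Step 4
Reactants: 7 methyl 2-(1,3-oxazol-5-ylmethyl)-1,3-oxazole-4-carboxylate
Product: 8 N-methoxy-N-methyl-2-(1,3-oxazol-5-ylmethyl)-1,3-oxazole-4-carboxamide
Conditions: MeNHOMe·HCl, AlMe3, CH2Cl2, 0 °C → rt; aq. potassium sodium tartrate
Reagents that add atoms: N,O-dimethylhydroxylamine hydrochloride, CNOC.Cl
Why: The aluminium amide made from AlMe3 and the hydroxylamine salt aminolyses the methyl ester directly (Weinreb amidation), and being a poor base it should leave the C2–H of ring B and the bridging CH2 alone.

Step 5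
Reactants: 8 Weinreb amide
Product: 9 1-[2-(1,3-oxazol-5-ylmethyl)-1,3-oxazol-4-yl]ethan-1-one
Conditions: MeMgBr (2.5 equiv), THF, −78 → 0 °C; aq. NH4Cl
Reagents that add atoms: methylmagnesium bromide, C[Mg]Br
Why: In the Weinreb ketone synthesis the magnesium chelate of the tetrahedral adduct persists until work-up, so addition should stop at the methyl ketone, and any reversible magnesiation at C2 of ring B is undone on quenching.

Step 6
Reactants: 10 (4S,5S)-2,2-dimethyl-1,3-dioxolane-4,5-dimethanol (2,3-O-isopropylidene-L-threitol)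
Product: 11 [(4S,5S)-5-(hydroxymethyl)-2,2-dimethyl-1,3-dioxolan-4-yl]methyl 4-methylbenzenesulfonate
Conditions: TsCl (1.05 equiv), Ag2O, KI (cat.), CH2Cl2, 0 °C → rt
Reagents that add atoms: 4-methylbenzenesulfonyl chloride, Cc1ccc(cc1)S(=O)(=O)Cl
Why: Silver-oxide-mediated monosulfonylation of a C2-symmetric diol, in which the two hydroxyls are equivalent so that only the degree of tosylation has to be controlled and no stereocentre is involved.

Step 7
Reactants: 11 monotosylate
Product: 12 [(4S,5S)-2,2,5-trimethyl-1,3-dioxolan-4-yl]methanol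
Conditions: LiBHEt3 (2.2 equiv), THF, 0 °C → rt
Reagents that add atoms: none
Why: SN2 displacement of the primary tosylate by hydride turns CH2OTs into the C6' methyl group, with the first equivalent consumed by the free hydroxyl and the ring stereocentres untouched.

Step 8
Reactants: 12 [(4S,5S)-2,2,5-trimethyl-1,3-dioxolan-4-yl]methanol
Product: 13 (4R,5S)-2,2,5-trimethyl-1,3-dioxolane-4-carbaldehyde
Conditions: DMP, pyridine, CH2Cl2, 0 °C → rt; used at once as a solution
Reagents that add atoms: none
Why: Buffered Dess–Martin oxidation of the primary alcohol should give the volatile α-alkoxy aldehyde without epimerisation at C4, whose descriptor changes from S to R only because the CIP priorities change.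

Step 9
Reactants: 9 methyl ketone; 13 (4R,5S)-2,2,5-trimethyl-1,3-dioxolane-4-carbaldehyde
Product: 15 (3S)-3-hydroxy-1-[2-(1,3-oxazol-5-ylmethyl)-1,3-oxazol-4-yl]-3-[(4S,5S)-2,2,5-trimethyl-1,3-dioxolan-4-yl]propan-1-one, via boron enolate 14 (not isolated)
Conditions: c-Hex2BCl, Et3N, Et2O, −78 → 0 °C; then 13 (1.5 equiv), −78 → −20 °C; MeOH, pH 7 buffer (NaH2PO4/Na2HPO4), H2O2, 0 °C
Reagents that add atoms: chlorodicyclohexylborane, ClB(C1CCCCC1)C1CCCCC1 (retained in 14 only, absent from 15)
Why: Soft enolisation gives boron enolate 14, whose aldol addition through a closed Zimmerman–Traxler transition state cannot involve chelation, so the aldehyde should react in its Cornforth or polar Felkin–Anh conformation with attack anti to the α C–O bond of the dioxolane, setting C3' as S (3',4'-anti).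

Step 10
Reactants: 15 aldol adduct; 16 13-methyltetradecanoic acid
Product: 17 (1S)-3-[2-(1,3-oxazol-5-ylmethyl)-1,3-oxazol-4-yl]-3-oxo-1-[(4R,5S)-2,2,5-trimethyl-1,3-dioxolan-4-yl]propyl 13-methyltetradecanoate
Conditions: DCC, DMAP (cat.), CH2Cl2, 0 °C → rt
Reagents that add atoms: none
Why: Steglich esterification of the only free hydroxyl (C3') with catalytic DMAP and no added amine base at low temperature, chosen to outrun E1cB loss of the β-acyloxy group; C3' keeps its configuration because its C–O bond is not broken.

Step 11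
Reactants: 17 β-acyloxy ketone
Product: 18 (1S,3R)-3-hydroxy-3-[2-(1,3-oxazol-5-ylmethyl)-1,3-oxazol-4-yl]-1-[(4R,5S)-2,2,5-trimethyl-1,3-dioxolan-4-yl]propyl 13-methyltetradecanoate
Conditions: (S)-Me-CBS [(3aS)-1-methyl-3,3-diphenyltetrahydro-1H,3H-pyrrolo[1,2-c][1,3,2]oxazaborole] (0.2 equiv), BH3·SMe2, THF, −30 °C; MeOH
Reagents that add atoms: none
Why: Corey–Bakshi–Shibata reduction in which the oxazolyl group acts as the large aryl-like substituent and the CH2 chain as the small one, so the (S)-oxazaborolidine should deliver hydride to give the R carbinol at C1' as it does with acetophenone, while ester and ketal are inert to the borane at this temperature.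

Step 12
Reactants: 18 hydroxy ester acetonide
Product: 19 (1R,3S,4R,5S)-1,4,5-trihydroxy-1-[2-(1,3-oxazol-5-ylmethyl)-1,3-oxazol-4-yl]hexan-3-yl 13-methyltetradecanoate (CNP0177198.1)
Conditions: AcOH–H2O (4:1), 50 °C; concentrate with toluene
Reagents that add atoms: none
Why: Acid hydrolysis of the isopropylidene ketal under mild aqueous acid with a base-free work-up, which should keep O3'→O4' acyl migration and ester hydrolysis slow and touches no stereocentre.

**Compound list**

1 | N-formylglycine | O=CNCC(=O)O | starting material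
2 | Meldrum's acid (2,2-dimethyl-1,3-dioxane-4,6-dione) | CC1(C)OC(=O)CC(=O)O1 | starting material
3 | N-[2-(2,2-dimethyl-4,6-dioxo-1,3-dioxan-5-ylidene)-2-hydroxyethyl]formamide | O=CNCC(O)=C1C(=O)OC(C)(C)OC1=O | intermediate
4 | L-serine methyl ester hydrochloride | Cl.N[C@@H](CO)C(=O)OC | starting material
5 | methyl N-(4-formamido-3-oxobutanoyl)-L-serinate | O=CNCC(=O)CC(=O)N[C@@H](CO)C(=O)OC | intermediate
6 | methyl 2-(4-formamido-3-oxobutanamido)-3-oxopropanoate (amido aldehyde; α-centre labile, no defined stereocentre) | O=CNCC(=O)CC(=O)NC(C=O)C(=O)OC | intermediate (not isolated)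
7 | methyl 2-(1,3-oxazol-5-ylmethyl)-1,3-oxazole-4-carboxylate | COC(=O)c1coc(Cc2cnco2)n1 | intermediate
8 | N-methoxy-N-methyl-2-(1,3-oxazol-5-ylmethyl)-1,3-oxazole-4-carboxamide | CON(C)C(=O)c1coc(Cc2cnco2)n1 | intermediate
9 | 1-[2-(1,3-oxazol-5-ylmethyl)-1,3-oxazol-4-yl]ethan-1-one | CC(=O)c1coc(Cc2cnco2)n1 | intermediate
10 | (4S,5S)-2,2-dimethyl-1,3-dioxolane-4,5-dimethanol | OC[C@@H]1OC(C)(C)O[C@H]1CO | starting material
11 | [(4S,5S)-5-(hydroxymethyl)-2,2-dimethyl-1,3-dioxolan-4-yl]methyl 4-methylbenzenesulfonate | OC[C@@H]1OC(C)(C)O[C@H]1COS(=O)(=O)c1ccc(C)cc1 | intermediate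
12 | [(4S,5S)-2,2,5-trimethyl-1,3-dioxolan-4-yl]methanol | OC[C@@H]1OC(C)(C)O[C@H]1C | intermediate
13 | (4R,5S)-2,2,5-trimethyl-1,3-dioxolane-4-carbaldehyde | O=C[C@@H]1OC(C)(C)O[C@H]1C | intermediate
14 | dicyclohexyl({1-[2-(1,3-oxazol-5-ylmethyl)-1,3-oxazol-4-yl]ethenyl}oxy)borane (boron enolate) | C=C(OB(C1CCCCC1)C1CCCCC1)c1coc(Cc2cnco2)n1 | intermediate (not isolated)
15 | (3S)-3-hydroxy-1-[2-(1,3-oxazol-5-ylmethyl)-1,3-oxazol-4-yl]-3-[(4S,5S)-2,2,5-trimethyl-1,3-dioxolan-4-yl]propan-1-one | O=C(C[C@H](O)[C@@H]1OC(C)(C)O[C@H]1C)c1coc(Cc2cnco2)n1 | intermediate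
16 | 13-methyltetradecanoic acid | CC(C)CCCCCCCCCCCC(=O)O | starting material
17 | (1S)-3-[2-(1,3-oxazol-5-ylmethyl)-1,3-oxazol-4-yl]-3-oxo-1-[(4R,5S)-2,2,5-trimethyl-1,3-dioxolan-4-yl]propyl 13-methyltetradecanoate | CC(C)CCCCCCCCCCCC(=O)O[C@@H](CC(=O)c1coc(Cc2cnco2)n1)[C@@H]1OC(C)(C)O[C@H]1C | intermediate
18 | (1S,3R)-3-hydroxy-3-[2-(1,3-oxazol-5-ylmethyl)-1,3-oxazol-4-yl]-1-[(4R,5S)-2,2,5-trimethyl-1,3-dioxolan-4-yl]propyl 13-methyltetradecanoate | CC(C)CCCCCCCCCCCC(=O)O[C@@H](C[C@@H](O)c1coc(Cc2cnco2)n1)[C@@H]1OC(C)(C)O[C@H]1C | intermediate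
19 | (1R,3S,4R,5S)-1,4,5-trihydroxy-1-[2-(1,3-oxazol-5-ylmethyl)-1,3-oxazol-4-yl]hexan-3-yl 13-methyltetradecanoate | CC(C)CCCCCCCCCCCC(=O)O[C@@H](C[C@@H](O)c1coc(Cc2cnco2)n1)[C@H](O)[C@H](C)O | target

**Step count**

Total: 12 steps. Longest linear sequence: 9 steps (steps 1–5 and 9–12, from N-formylglycine); the aldehyde branch (steps 6–8) joins at step 9.

**Steps most likely to fail**

1. Step 3. The amido aldehyde 6 may be consumed before both rings close: by self-condensation through its enol, by C-cyclisation of the acidic chain methylene onto the aldehyde once the amide rotates, or by over-oxidation of that methylene by the periodinane. Halogenation of the β-keto amide enol by the phosphonium iodide would be a further drain. The fallback closes the two rings one at a time by single cyclodehydrations and never forms the aldehyde. It sets out from 5.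
 - Silylation (TBSCl, imidazole, DMF, 0 °C) should give methyl O-[tert-butyl(dimethyl)silyl]-N-(4-formamido-3-oxobutanoyl)-L-serinate F1.
 - Robinson–Gabriel cyclodehydration of its formamido ketone (PPh3, C2Cl6, Et3N, MeCN, rt) should close ring B to methyl O-[tert-butyl(dimethyl)silyl]-N-[2-(1,3-oxazol-5-yl)acetyl]-L-serinate F2.
 - HF·pyridine (THF, 0 °C) should free the alcohol methyl N-[2-(1,3-oxazol-5-yl)acetyl]-L-serinate F3.
 - Cyclodehydration with bis(2-methoxyethyl)aminosulfur trifluoride (CH2Cl2, −20 °C) should give methyl (4S)-2-(1,3-oxazol-5-ylmethyl)-4,5-dihydro-1,3-oxazole-4-carboxylate F4, which is not isolated; BrCCl3 and DBU (0 °C) should dehydrogenate it to ring A.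
 - The sequence comes back to the route at 7.

2. Step 9. Facial discrimination at the aldehyde in the closed transition state may be poor, giving the C3' epimer, or enolisation may stall because the borane is tied up by the oxazole nitrogens. The fallback is an open-transition-state Mukaiyama aldol that sets out from 9.
 - TMSOTf and Et3N (CH2Cl2, 0 °C) should give the enol silane 2-(1,3-oxazol-5-ylmethyl)-4-[1-(trimethylsilyloxy)ethenyl]-1,3-oxazole F5.
 - BF3·OEt2 (CH2Cl2, −78 °C), a monodentate Lewis acid that cannot chelate, should activate 13 so that F5 adds in the polar Felkin–Anh sense.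
 - The sequence comes back to the route at the 3',4'-anti adduct 15.

3. Step 10. The newly attached carboxylate may be lost from the β-acyloxy ketone by base-promoted E1cB elimination, or 15 may undergo retro-aldol cleavage during acylation; this liability lasts until the ketone is reduced. The fallback reduces first and acylates afterwards, and sets out from 15.
 - Narasaka–Prasad reduction (Et2BOMe, NaBH4, THF–MeOH, −78 °C) should give the 1',3'-syn diol (1R,3S)-1-[2-(1,3-oxazol-5-ylmethyl)-1,3-oxazol-4-yl]-3-[(4S,5S)-2,2,5-trimethyl-1,3-dioxolan-4-yl]propane-1,3-diol F6; hydride adds to the boron chelate of the β-hydroxy ketone, which sets C1' as R without a chiral reagent.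
 - Silylation of the less hindered C1' hydroxyl (TBSCl, 1.05 equiv, imidazole, DMF, 0 °C) should give (1S,3R)-3-{[tert-butyl(dimethyl)silyl]oxy}-3-[2-(1,3-oxazol-5-ylmethyl)-1,3-oxazol-4-yl]-1-[(4S,5S)-2,2,5-trimethyl-1,3-dioxolan-4-yl]propan-1-ol F7.
 - Steglich esterification with 16 (DCC, DMAP, CH2Cl2) should give (1S,3R)-3-{[tert-butyl(dimethyl)silyl]oxy}-3-[2-(1,3-oxazol-5-ylmethyl)-1,3-oxazol-4-yl]-1-[(4R,5S)-2,2,5-trimethyl-1,3-dioxolan-4-yl]propyl 13-methyltetradecanoate F8, which has no carbonyl β to the ester.
 - HF·pyridine (THF–pyridine, 0 °C) should remove the silyl ether; the sequence comes back to the route at 18 and replaces steps 10 and 11.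

**Further compounds**

F1 | step 3 | methyl O-[tert-butyl(dimethyl)silyl]-N-(4-formamido-3-oxobutanoyl)-L-serinate | O=CNCC(=O)CC(=O)N[C@@H](CO[Si](C)(C)C(C)(C)C)C(=O)OC
F2 | step 3 | methyl O-[tert-butyl(dimethyl)silyl]-N-[2-(1,3-oxazol-5-yl)acetyl]-L-serinate | O=C(Cc1cnco1)N[C@@H](CO[Si](C)(C)C(C)(C)C)C(=O)OC
F3 | step 3 | methyl N-[2-(1,3-oxazol-5-yl)acetyl]-L-serinate | O=C(Cc1cnco1)N[C@@H](CO)C(=O)OC
F4 | step 3 | methyl (4S)-2-(1,3-oxazol-5-ylmethyl)-4,5-dihydro-1,3-oxazole-4-carboxylate | COC(=O)[C@@H]1COC(Cc2cnco2)=N1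
F5 | step 9 | 2-(1,3-oxazol-5-ylmethyl)-4-[1-(trimethylsilyloxy)ethenyl]-1,3-oxazole | C=C(O[Si](C)(C)C)c1coc(Cc2cnco2)n1
F6 | step 10 | (1R,3S)-1-[2-(1,3-oxazol-5-ylmethyl)-1,3-oxazol-4-yl]-3-[(4S,5S)-2,2,5-trimethyl-1,3-dioxolan-4-yl]propane-1,3-diol | O[C@H](C[C@H](O)[C@@H]1OC(C)(C)O[C@H]1C)c1coc(Cc2cnco2)n1
F7 | step 10 | (1S,3R)-3-{[tert-butyl(dimethyl)silyl]oxy}-3-[2-(1,3-oxazol-5-ylmethyl)-1,3-oxazol-4-yl]-1-[(4S,5S)-2,2,5-trimethyl-1,3-dioxolan-4-yl]propan-1-ol | CC(C)(C)[Si](C)(C)O[C@H](C[C@H](O)[C@@H]1OC(C)(C)O[C@H]1C)c1coc(Cc2cnco2)n1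
F8 | step 10 | (1S,3R)-3-{[tert-butyl(dimethyl)silyl]oxy}-3-[2-(1,3-oxazol-5-ylmethyl)-1,3-oxazol-4-yl]-1-[(4R,5S)-2,2,5-trimethyl-1,3-dioxolan-4-yl]propyl 13-methyltetradecanoate | CC(C)CCCCCCCCCCCC(=O)O[C@@H](C[C@@H](O[Si](C)(C)C(C)(C)C)c1coc(Cc2cnco2)n1)[C@@H]1OC(C)(C)O[C@H]1C
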